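**Retrosynthetic overview**

1. Ring B (O1–C2–C3–C3a–C7a) is closed last: the C2 hydroxyl adds to the C7a carbonyl of a 6-allyl-6-alkyl-3,4-dimethoxycyclohexadienone and methanol is lost (C6–OMe becomes the C6 ketone). The C3a–allyl bond comes from Hosomi–Sakurai allylation of a p-quinone monoketal cation, anti to the C3 methyl.
2. The quinone monoketal (ring A, C3a–C4–C5–C6–C7–C7a) comes from a 2-alkyl-4,5-dimethoxyphenol with PhI(OAc)2/MeOH, so ring A enters the synthesis as a benzene ring.
3. Key disconnection: the aryl–C2 bond and the C3–C3a bond are formed together in one enantioselective palladium-catalysed three-component conjunctive cross-coupling of (3,4,5-trimethoxyphenyl)lithium, an (E)-propenylboronic ester and an aryl triflate; boron on C2 is then oxidised to O1.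
4. Enabling feature: C2 is a carbinol carbon (bonded to O1) that carries the aryl group and sits next to C3(H)(CH3), which is bonded to C3a of a six-membered ring at the oxidation level of a 1,2,4-trioxygenated benzene. This 2,3-trans O–C(Ar)–C(Me)–C(aryl) array is what an anti arylative 1,2-boronate shift across an E-propenyl–boron unit delivers.
5. Ring order: benzene ring A (bought) → dearomatised ring A (steps 9 and 10) → ring B (step 10).

Key step: step 6

Assumption: the (Rp,Rp) antipode of MandyPhos, Fe[η5-C5H3(PAr2)(CH(NMe2)Ph)]2 with Ar = 4-methoxy-3,5-dimethylphenyl, is taken to deliver the (1S,2R) boronic ester 13; if the sense of induction is the opposite, the (Sp,Sp) ligand is used with no other change. "mac" is the cyclic boronic ester of cis-1,2-dimethylacenaphthylene-1,2-diol; locants C2 to C7a and O1 are those of the target benzofuranone.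

**Route**

Step 1
Reactants: 1 2-hydroxy-4,5-dimethoxybenzaldehyde
Product: 2 2-(benzyloxy)-4,5-dimethoxybenzaldehyde
Conditions: BnBr, K2CO3, DMF, 60 °C
Reagents that add atoms: benzyl bromide, BrCc1ccccc1
Why: Williamson O-alkylation of the only acidic site, the phenol, leaves the aldehyde untouched.

Step 2
Reactants: 2 2-(benzyloxy)-4,5-dimethoxybenzaldehyde
Product: 4 2-(benzyloxy)-4,5-dimethoxyphenol, via aryl formate 3 (not isolated)
Conditions: mCPBA, CH2Cl2, 0 °C to rt; then K2CO3 (cat.), MeOH, rt
Reagents that add atoms: 3-chloroperoxybenzoic acid (mCPBA), OOC(=O)c1cccc(Cl)c1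
Why: Baeyer–Villiger (Dakin-type) oxidation, in which the electron-rich aryl group migrates to give formate 3, which methanolysis cleaves to the phenol.

Step 3
Reactants: 4 2-(benzyloxy)-4,5-dimethoxyphenol
Product: 5 2-(benzyloxy)-4,5-dimethoxyphenyl trifluoromethanesulfonate
Conditions: Tf2O, pyridine, CH2Cl2, 0 °C
Reagents that add atoms: trifluoromethanesulfonic anhydride, O=S(=O)(OS(=O)(=O)C(F)(F)F)C(F)(F)F
Why: O-sulfonylation of the phenol gives the aryl triflate needed for oxidative addition; the ethers are inert.

Step 4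
Reactants: 6 acenaphthylene-1,2-dione
Product: 7 cis-1,2-dimethylacenaphthylene-1,2-diol (mac diol, meso)
Conditions: AlMe3, toluene, 0 °C to rt; aqueous work-up; recrystallisation
Reagents that add atoms: trimethylaluminium, C[Al](C)C
Why: Twofold 1,2-addition of methyl to the 1,2-dione, the second methyl expected to enter anti to the bulky aluminium alkoxide so that the cis diol needed for a cyclic boronic ester predominates and is purified by crystallisation.

Step 5
Reactants: 7 cis-1,2-dimethylacenaphthylene-1,2-diol; 8 (E)-prop-1-en-1-ylboronic acid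
Product: 9 (E)-prop-1-en-1-yl-B(mac)
Conditions: MgSO4, CH2Cl2, rt
Reagents that add atoms: none
Why: Boronic ester condensation driven by the drying agent; the E geometry of the propenyl group is not affected.

Step 6
Reactants: 10 5-bromo-1,2,3-trimethoxybenzene; 9 (E)-prop-1-en-1-yl-B(mac); 5 2-(benzyloxy)-4,5-dimethoxyphenyl trifluoromethanesulfonate
Product: 13 B(mac) ester of [(1S,2R)-2-[2-(benzyloxy)-4,5-dimethoxyphenyl]-1-(3,4,5-trimethoxyphenyl)propyl]boronic acid, via aryllithium 11 (not isolated), via boron ate complex 12 (not isolated)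
Conditions: 10, n-BuLi, THF, −78 °C; then 9, −78 °C to rt; then 5, Pd(OAc)2 (3 mol %), (Rp,Rp)-MandyPhos (3.6 mol %), THF, 60 °C
Reagents that add atoms: none
Why: Aryllithium 11 adds to boron of 9 to give the four-coordinate ate complex 12; the divalent arylpalladium species formed from 5 by oxidative addition to zerovalent palladium binds the propenyl π-bond and triggers a 1,2-shift of the trimethoxyphenyl group from boron to the α-carbon (the aryl–C2 bond) anti to palladium, and C–C reductive elimination then joins C3 to the benzene carbon that becomes C3a. The closest known reaction type is the enantio- and diastereoselective palladium-catalysed conjunctive cross-coupling of β-substituted alkenyl-B(mac) ate complexes with aryl triflates. No ring is closed in this step; ring B is closed in step 10 through the oxygen that replaces boron. The C2/C3 relative configuration follows from stereospecific anti addition of the two aryl groups across the E double bond, which is the array that becomes 2,3-trans once O1 bridges C2 and C7a with retention, and the absolute configuration of both centres is set by the alkene face that the MandyPhos-bound palladium selects. The step needs the conjunctive pathway to win over direct Suzuki–Miyaura transfer of the propenyl or aryl group and over β-hydride elimination; the hindered, poorly transmetallating mac ligand on boron and the fast reductive elimination from the ferrocenyl bisphosphine complex are expected to secure this.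

Step 7
Reactants: 13 B(mac) ester of [(1S,2R)-2-[2-(benzyloxy)-4,5-dimethoxyphenyl]-1-(3,4,5-trimethoxyphenyl)propyl]boronic acid
Product: 14 (1S,2S)-2-[2-(benzyloxy)-4,5-dimethoxyphenyl]-1-(3,4,5-trimethoxyphenyl)propan-1-ol
Conditions: H2O2 (30 % aq.), NaOH (3 M aq.), THF, 0 °C to rt
Reagents that add atoms: hydrogen peroxide, OO
Why: Oxidation of the C–B bond by hydroperoxide (1,2-shift of carbon from boron to oxygen) proceeds with retention at C2 and places the future O1 on C2.

Step 8
Reactants: 14 (1S,2S)-2-[2-(benzyloxy)-4,5-dimethoxyphenyl]-1-(3,4,5-trimethoxyphenyl)propan-1-ol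
Product: 15 2-[(1S,2S)-1-hydroxy-1-(3,4,5-trimethoxyphenyl)propan-2-yl]-4,5-dimethoxyphenol
Conditions: H2 (1 atm), Pd/C (10 %), EtOAc, rt
Reagents that add atoms: none
Why: Hydrogenolysis of the aryl benzyl ether over palladium on carbon; the secondary benzylic alcohol should survive under neutral conditions at 1 atm.

Step 9
Reactants: 15 2-[(1S,2S)-1-hydroxy-1-(3,4,5-trimethoxyphenyl)propan-2-yl]-4,5-dimethoxyphenol
Product: 16 2-[(1S,2S)-1-hydroxy-1-(3,4,5-trimethoxyphenyl)propan-2-yl]-4,4,5-trimethoxycyclohexa-2,5-dien-1-one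
Conditions: PhI(OAc)2, MeOH, 0 °C; NaHCO3 work-up
Reagents that add atoms: methanol, CO
Why: Oxidative dearomatisation of the 4-methoxyphenol by the hypervalent iodine reagent, with methanol adding para to the phenol oxygen (at C5) to give the p-quinone monoketal; no stereocentre is touched.

Step 10
Reactants: 16 2-[(1S,2S)-1-hydroxy-1-(3,4,5-trimethoxyphenyl)propan-2-yl]-4,4,5-trimethoxycyclohexa-2,5-dien-1-one
Product: 18 (2S,3S,3aS)-3a-allyl-5-methoxy-3-methyl-2-(3,4,5-trimethoxyphenyl)-3,3a-dihydro-1-benzofuran-6(2H)-one, via open-chain allyl dienone 17 (not isolated)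
Conditions: CH2=CHCH2SiMe3 (3 equiv), Me3SiOTf (0.2 equiv), CH2Cl2, −78 to −30 °C; aq. NaHCO3
Reagents that add atoms: allyltrimethylsilane, C=CC[Si](C)(C)C
Why: Proposed new method: Me3SiOTf should ionise the dimethyl ketal of 16 to a 4-methoxyphenoxonium-type cation whose side-chain-bearing α-carbon (future C3a) is the electrophilic terminus (the other α-carbon, C7, is deactivated as part of the methoxy enol ether), so Hosomi–Sakurai attack there gives 17, with the allyl group entering anti to the carbinol arm in the conformer that has C3–H eclipsing the C7a carbonyl, or anti to the C3 methyl if the hemiketal has already closed (both give the 3-methyl/3a-allyl trans relation); the C2 hydroxyl of 17 then adds to the C7a carbonyl (5-exo-trig) and the hemiketal loses methanol through the vinylogous oxocarbenium ion to give 18; the closest known reaction types are the Lewis-acid-promoted cationic (3+2) cycloaddition of 2-allyl-4,4,5-trimethoxycyclohexadienone with (E)-propenylarenes, in which a π-nucleophile attacks the same substituted α-carbon, and the Sakurai allylation of quinone monoketals α to the carbonyl.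

**Compound list**

1 | 2-hydroxy-4,5-dimethoxybenzaldehyde | O=Cc1cc(OC)c(OC)cc1O | starting material
2 | 2-(benzyloxy)-4,5-dimethoxybenzaldehyde | O=Cc1cc(OC)c(OC)cc1OCc1ccccc1 | intermediate
3 | 2-(benzyloxy)-4,5-dimethoxyphenyl formate | O=COc1cc(OC)c(OC)cc1OCc1ccccc1 | intermediate (not isolated)
4 | 2-(benzyloxy)-4,5-dimethoxyphenol | Oc1cc(OC)c(OC)cc1OCc1ccccc1 | intermediate
5 | 2-(benzyloxy)-4,5-dimethoxyphenyl trifluoromethanesulfonate | O=S(=O)(Oc1cc(OC)c(OC)cc1OCc1ccccc1)C(F)(F)F | intermediate
6 | acenaphthylene-1,2-dione | O=C1C(=O)c2cccc3cccc1c23 | starting material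
7 | (1R,2S)-1,2-dimethyl-1,2-dihydroacenaphthylene-1,2-diol (cis, meso; mac diol) | C[C@]1(O)c2cccc3cccc(c23)[C@@]1(C)O | intermediate
8 | (E)-prop-1-en-1-ylboronic acid | C/C=C/B(O)O | starting material
9 | (E)-prop-1-en-1-yl-B(mac) | C/C=C/B1O[C@@]2(C)c3cccc4cccc(c34)[C@@]2(C)O1 | intermediate
10 | 5-bromo-1,2,3-trimethoxybenzene | COc1cc(Br)cc(OC)c1OC | starting material
11 | (3,4,5-trimethoxyphenyl)lithium | [Li]c1cc(OC)c(OC)c(OC)c1 | intermediate (not isolated)
12 | lithium (E)-propenyl(3,4,5-trimethoxyphenyl)borate, mac ester | [Li+].C/C=C/[B-]1(c2cc(OC)c(OC)c(OC)c2)O[C@@]3(C)c4cccc5cccc(c45)[C@@]3(C)O1 | intermediate (not isolated)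
13 | B(mac) ester of [(1S,2R)-2-[2-(benzyloxy)-4,5-dimethoxyphenyl]-1-(3,4,5-trimethoxyphenyl)propyl]boronic acid | C[C@@H](c1cc(OC)c(OC)cc1OCc1ccccc1)[C@@H](c1cc(OC)c(OC)c(OC)c1)B1O[C@@]2(C)c3cccc4cccc(c34)[C@@]2(C)O1 | intermediate
14 | (1S,2S)-2-[2-(benzyloxy)-4,5-dimethoxyphenyl]-1-(3,4,5-trimethoxyphenyl)propan-1-ol | O[C@H](c1cc(OC)c(OC)c(OC)c1)[C@H](c1cc(OC)c(OC)cc1OCc1ccccc1)C | intermediate
15 | 2-[(1S,2S)-1-hydroxy-1-(3,4,5-trimethoxyphenyl)propan-2-yl]-4,5-dimethoxyphenol | O[C@H](c1cc(OC)c(OC)c(OC)c1)[C@H](c1cc(OC)c(OC)cc1O)C | intermediate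
16 | 2-[(1S,2S)-1-hydroxy-1-(3,4,5-trimethoxyphenyl)propan-2-yl]-4,4,5-trimethoxycyclohexa-2,5-dien-1-one | O[C@H](c1cc(OC)c(OC)c(OC)c1)[C@H](C1=CC(OC)(OC)C(OC)=CC1=O)C | intermediate
17 | (6S)-6-allyl-6-[(1S,2S)-1-hydroxy-1-(3,4,5-trimethoxyphenyl)propan-2-yl]-3,4-dimethoxycyclohexa-2,4-dien-1-one | C=CC[C@@]1(C=C(OC)C(OC)=CC1=O)[C@H](C)[C@H](O)c1cc(OC)c(OC)c(OC)c1 | intermediate (not isolated)
18 | (2S,3S,3aS)-3a-allyl-5-methoxy-3-methyl-2-(3,4,5-trimethoxyphenyl)-3,3a-dihydro-1-benzofuran-6(2H)-one (2-aryl/3-methyl trans, 3-methyl/3a-allyl trans) | C=CC[C@]12C=C(OC)C(=O)C=C1O[C@H](c1cc(OC)c(OC)c(OC)c1)[C@H]2C | target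

**Summary**

Total step count: 10. Longest linear sequence: 8 steps (steps 1, 2, 3, 6, 7, 8, 9, 10).

Steps most likely to fail:

1. Step 10 (Proposed new method). What may go wrong: the allylsilane may attack the ketal carbon C5 instead of C3a; the β-silyl cation may cyclise onto the C7a oxygen instead of losing silicon; the cation may lose the C3 proton (o-quinone methide formation, which erases C3); or the facial selectivity at C3a may be poor. Fallback with known chemistry, in which the allyl group is installed before the heterocycle: setting out from 10 and 8, a Suzuki–Miyaura coupling (Pd(PPh3)4, K2CO3, dioxane–water, 90 °C) would give (E)-1,2,3-trimethoxy-5-(prop-1-en-1-yl)benzene F1. Commercial 3,4-dimethoxyphenol would be O-allylated (allyl bromide, K2CO3, acetone) to 4-(allyloxy)-1,2-dimethoxybenzene F2, rearranged (aromatic Claisen, N,N-diethylaniline, 190 °C) to 2-allyl-4,5-dimethoxyphenol F3 and oxidised (PhI(OAc)2, MeOH) to 2-allyl-4,4,5-trimethoxycyclohexa-2,5-dien-1-one F4. The SnCl4-promoted cationic (3+2) cycloaddition of F4 with F1 (CH2Cl2, −78 °C; C3–C3a then O1–C2 bond formation, loss of two methanol) is the established entry to 3a-allyl hydrobenzofuranones and should give the 2,3-trans adducts as racemates. The adduct with the relative configuration of the target would be separated from its isomers and resolved by preparative HPLC on a chiral stationary phase into 18 and its enantiomer (2R,3R,3aR)-3a-allyl-5-methoxy-3-methyl-2-(3,4,5-trimethoxyphenyl)-3,3a-dihydro-1-benzofuran-6(2H)-one F5. The fallback comes back to the route at 18.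

2. Step 6. What may go wrong: slow oxidative addition of the hindered, electron-rich ortho-alkoxy triflate; direct Suzuki–Miyaura transfer from the ate complex; β-hydride elimination before reductive elimination; or insufficient enantioselectivity. Fallback, which keeps the aryl–C2 bond formation but makes it at the ketone level: setting out from 5, palladium-catalysed α-arylation of the zinc enolate of commercial 4-propanoylmorpholine (LiN(SiMe3)2, ZnCl2; Pd(dba)2, P(t-Bu)3, THF) would give racemic 2-[2-(benzyloxy)-4,5-dimethoxyphenyl]-1-(morpholin-4-yl)propan-1-one F6. Addition of aryllithium 11 (from 10, THF, −78 °C) would give racemic 2-[2-(benzyloxy)-4,5-dimethoxyphenyl]-1-(3,4,5-trimethoxyphenyl)propan-1-one F7. Noyori asymmetric hydrogenation under dynamic kinetic resolution (RuCl2(xylBINAP)(DAIPEN), KOt-Bu, H2, i-PrOH; the base racemises the α-aryl centre and hydride adds in the Felkin–Anh sense, anti to the aryl group) should then give 14, where the fallback rejoins the route.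

3. Step 8. What may go wrong: over-reduction, that is, hydrogenolysis of the electron-rich benzylic C2–O bond competing with debenzylation. Fallback, which reverses the order of deprotection and oxidation: setting out from 13, hydrogenolysis (H2, Pd/C, EtOAc) at the boronic ester stage, where no benzylic C–O bond other than the benzyl ether is present, would give the B(mac) ester of [(1S,2R)-2-(2-hydroxy-4,5-dimethoxyphenyl)-1-(3,4,5-trimethoxyphenyl)propyl]boronic acid F8. Mild oxidation (NaBO3·4H2O, THF–water, rt) would then give 15, where the fallback rejoins the route.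

**Further compounds**

F1 | step 10 | (E)-1,2,3-trimethoxy-5-(prop-1-en-1-yl)benzene | C/C=C/c1cc(OC)c(OC)c(OC)c1
F2 | step 10 | 4-(allyloxy)-1,2-dimethoxybenzene | C=CCOc1ccc(OC)c(OC)c1
F3 | step 10 | 2-allyl-4,5-dimethoxyphenol | C=CCc1cc(OC)c(OC)cc1O
F4 | step 10 | 2-allyl-4,4,5-trimethoxycyclohexa-2,5-dien-1-one | C=CCC1=CC(OC)(OC)C(OC)=CC1=O
F5 | step 10 | (2R,3R,3aR)-3a-allyl-5-methoxy-3-methyl-2-(3,4,5-trimethoxyphenyl)-3,3a-dihydro-1-benzofuran-6(2H)-one (enantiomer of 18) | C=CC[C@@]12C=C(OC)C(=O)C=C1O[C@@H](c1cc(OC)c(OC)c(OC)c1)[C@@H]2C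
F6 | step 6 | rac-2-[2-(benzyloxy)-4,5-dimethoxyphenyl]-1-(morpholin-4-yl)propan-1-one | CC(C(=O)N1CCOCC1)c1cc(OC)c(OC)cc1OCc1ccccc1
F7 | step 6 | rac-2-[2-(benzyloxy)-4,5-dimethoxyphenyl]-1-(3,4,5-trimethoxyphenyl)propan-1-one | CC(C(=O)c1cc(OC)c(OC)c(OC)c1)c1cc(OC)c(OC)cc1OCc1ccccc1
F8 | step 8 | B(mac) ester of [(1S,2R)-2-(2-hydroxy-4,5-dimethoxyphenyl)-1-(3,4,5-trimethoxyphenyl)propyl]boronic acid | C[C@@H](c1cc(OC)c(OC)cc1O)[C@@H](c1cc(OC)c(OC)c(OC)c1)B1O[C@@]2(C)c3cccc4cccc(c34)[C@@]2(C)O1
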